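**Plan**

1. Labels: the upper flavan has rings A, C, B and unprimed atoms. The lower flavan-3-ol has rings D, F, E and primed atoms. After removal of the benzyl ethers and the 3'-acetate, ring F is cut at O1'–C2' and C3'–C4'.
2. The cut works because ring F is a chroman whose C4' is a bare methylene on ring D and whose C2' aryl and C3' oxygen are cis. It therefore maps onto a [4+2] adduct of the ring D ortho-quinone methide (O1'=C8a'–C4a'=C4'H2) and a (Z)-2-arylvinyl acetate.
3. Further cuts are C4a'–C4' (ortho-formylation), C4–C8' (aryllithium plus flavanone, then C4–O exchanged for C4–H) and C2–ring B (conjugate addition to a chromone).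
4. Forward: rings A and C come with the chromone. Ring B, then ring D, then C4' are attached, rings E and F arrive together in the cycloaddition, and deprotection ends the route.
5. Stereochemistry: C2 (S) comes from a ligand-controlled rhodium 1,4-addition. C4 (S, cis to ring B) comes from axial hydride delivery to the C4 cation on the face anti to ring B. The cis C2'/C3' pair comes from suprafacial addition to the Z alkene, and its absolute sense (R,R) from a chiral phosphoric acid.

Key step: step 11

Assumption: the antipode of the bisphosphine (step 2) is written as the enone-insertion model and analogy suggest, the other antipode being equally available should the sense prove opposite; step 11 is written for whichever of the two equally available phosphoric acid antipodes gives 17; 3,5-bis(benzyloxy)phenol is treated as a catalogue chemical.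

**Step 1**
Reactants: 1 7-hydroxychromone
Product: 2 7-(benzyloxy)chromone
Conditions: BnBr, K2CO3, acetone, reflux
Reagents that add atoms: benzyl bromide, BrCc1ccccc1
Why: Williamson ether synthesis on the acidic 7-OH, with a carbonate base too weak to open the pyrone ring.

**Step 2**
Reactants: 2 7-(benzyloxy)chromone; 3 4-(benzyloxy)phenylboronic acid
Product: 4 (2S)-7-(benzyloxy)-2-[4-(benzyloxy)phenyl]chroman-4-one
Conditions: [Rh(OH)(cod)]2 (catalytic), (S)-2,2'-bis[bis(3,4,5-trifluorophenyl)phosphino]-6,6'-dimethoxybiphenyl, toluene/H2O, rt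
Reagents that add atoms: none
Why: Hayashi–Miyaura asymmetric 1,4-addition of an arylboronic acid to a chromone, a known entry to flavanones in which the ligand sets C2 as S and the base-free, room-temperature conditions avoid ring opening and racemisation of the flavanone.

**Step 3**
Reactants: 5 3,5-bis(benzyloxy)phenol
Product: 6 1,3-bis(benzyloxy)-5-(methoxymethoxy)benzene
Conditions: NaH, MOMCl, DMF, 0 °C
Reagents that add atoms: chloromethyl methyl ether, COCCl
Why: Standard O-alkylation of a phenoxide, the MOM acetal being chosen because it marks the future O1', is the best ortho-director on the ring and leaves under mild acid.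

**Step 4**
Reactants: 6 1,3-bis(benzyloxy)-5-(methoxymethoxy)benzene; 4 (2S)-7-(benzyloxy)-2-[4-(benzyloxy)phenyl]chroman-4-one
Product: 8 (2S,4S)-7-(benzyloxy)-2-[4-(benzyloxy)phenyl]-4-[2,4-bis(benzyloxy)-6-(methoxymethoxy)phenyl]chroman-4-ol (4-OH cis and ring D trans to ring B), via aryllithium 7 (not isolated)
Conditions: n-BuLi, THF, 0 °C; then 4 premixed with LaCl3·2LiCl, THF, −78 → −20 °C; aq NH4Cl
Reagents that add atoms: n-butyllithium, [Li]CCCC (gives the lithium of 7)
Why: Directed ortho-metalation, in which the chelating MOM oxygen steers the base to one of the two equivalent sites between OMOM and OBn, is followed by the known 1,2-addition of a 2,4,6-trioxygenated aryllithium to a flavan-4-one with an oxophilic lanthanum salt favouring addition over enolisation, and the C4 carbinol centre expected from axial attack anti to ring B is erased in step 5.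

**Step 5**
Reactants: 8 (2S,4S)-4-aryl-chroman-4-ol described in step 4
Product: 9 (2S,4S)-7-(benzyloxy)-2-[4-(benzyloxy)phenyl]-4-[2,4-bis(benzyloxy)-6-(methoxymethoxy)phenyl]chroman (2,4-cis)
Conditions: Et3SiH, CF3CO2H (few equiv), CH2Cl2, −78 → −40 °C
Reagents that add atoms: none
Why: Kursanov–Parnes ionic hydrogenation, in which the doubly benzylic tertiary alcohol ionises in the cold and the silane delivers hydride along the axial trajectory on the face opposite the equatorial ring B (the sense seen in borohydride reduction of flavanones), so ring D ends equatorial and cis to ring B while the short cold exposure spares the MOM acetal and the O1–C2 bond.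

**Step 6**
Reactants: 9 (2S,4S)-2,4-cis-4-arylflavan MOM ether
Product: 10 3,5-bis(benzyloxy)-2-{(2S,4S)-7-(benzyloxy)-2-[4-(benzyloxy)phenyl]chroman-4-yl}phenol
Conditions: p-TsOH·H2O (catalytic), MeOH/THF, 40 °C
Reagents that add atoms: none
Why: Acid-catalysed transacetalisation of a phenolic MOM ether to methanol, which runs under far milder acid than ionisation of the benzyl ethers, of O1–C2 or of the C4–C8' bond of this 5-deoxy flavan.

**Step 7**
Reactants: 10 3,5-bis(benzyloxy)-2-(flavan-4-yl)phenol
Product: 11 4,6-bis(benzyloxy)-3-{(2S,4S)-7-(benzyloxy)-2-[4-(benzyloxy)phenyl]chroman-4-yl}-2-hydroxybenzaldehyde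
Conditions: MgCl2, Et3N, (CH2O)n, THF, reflux; dilute HCl
Reagents that add atoms: paraformaldehyde (reacts as formaldehyde), C=O
Why: Casnati–Skattebøl formylation goes through a magnesium phenoxide–formaldehyde chelate and is ortho-specific, so the carbon enters at the only free ortho position (C4a') and not at C6' between the two benzyloxy groups.

**Step 8**
Reactants: 11 ring D salicylaldehyde
Product: 12 3,5-bis(benzyloxy)-2-{(2S,4S)-7-(benzyloxy)-2-[4-(benzyloxy)phenyl]chroman-4-yl}-6-(hydroxymethyl)phenol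
Conditions: NaBH4, THF/MeOH, 0 °C; pH 7 buffer
Reagents that add atoms: none
Why: Borohydride reduction of an aryl aldehyde, kept cold and worked up at neutral pH because the trioxygenated salicyl alcohol loses water easily.

**Step 9**
Reactants: 13 3,4-bis(benzyloxy)benzaldehyde
Product: 14 1,2-bis(benzyloxy)-4-ethynylbenzene
Conditions: dimethyl (1-diazo-2-oxopropyl)phosphonate, K2CO3, MeOH/THF, rt
Reagents that add atoms: dimethyl (1-diazo-2-oxopropyl)phosphonate, CC(=O)C(=[N+]=[N-])P(=O)(OC)OC
Why: Ohira–Bestmann variant of the Seyferth–Gilbert homologation, a routine one-carbon conversion of aryl aldehydes into terminal alkynes that tolerates benzyl ethers.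

**Step 10**
Reactants: 14 1,2-bis(benzyloxy)-4-ethynylbenzene
Product: 15 (Z)-2-[3,4-bis(benzyloxy)phenyl]ethenyl acetate
Conditions: AcOH, Ru(methallyl)2(dppb) (catalytic), toluene, 50 °C
Reagents that add atoms: acetic acid, CC(=O)O
Why: Ruthenium-catalysed anti-Markovnikov hydro-acyloxylation of a terminal arylacetylene through a vinylidene complex, known to give the (Z)-enol ester by attack of the carboxylate at the terminal carbon.

**Step 11**
Reactants: 12 ring D salicyl alcohol; 15 (Z)-2-[3,4-bis(benzyloxy)phenyl]ethenyl acetate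
Product: 17 (2R,3R)-5,7-bis(benzyloxy)-2-[3,4-bis(benzyloxy)phenyl]-8-{(2S,4S)-7-(benzyloxy)-2-[4-(benzyloxy)phenyl]chroman-4-yl}chroman-3-yl acetate, via ring D ortho-quinone methide 16 (not isolated)
Conditions: 3,3'-bis(2,4,6-triisopropylphenyl)-1,1'-binaphthyl-2,2'-diyl hydrogen phosphate (10 mol %, in the antipode that leads to the 2'R,3'R adduct), 5 Å MS, toluene, 0 °C → rt, 12 added slowly to 15 (3 equiv)
Reagents that add atoms: none
Why: Proposed new method: the phosphoric acid ionises the benzylic C4'–OH of 12, which is pushed out by the oxygen donors at C5', C7' and C8a', and holds the resulting ortho-quinone methide 16 by a hydrogen bond to O1', after which 16 reacts as an electron-poor 1-oxadiene with the electron-rich alkene 15 in an inverse-demand, concerted but asynchronous hetero-Diels–Alder addition. The closest known reactions are [4+2] additions of ortho-quinone methides to β-substituted styrenes such as anethole and to enol ethers, and phosphoric-acid-catalysed enantioselective ortho-quinone methide cycloadditions, whereas an enol ester of an arylacetaldehyde has not served as the two-atom partner. Ring F closes in one six-membered [4+2] event in which O1'–C8a'–C4a'–C4' supplies four atoms and C2'–C3' two, with C3'–C4' bond formation running ahead of O1'–C2'. The required regiochemistry (aryl at C2') follows because the para-benzyloxy group of ring E stabilises developing positive charge at C2' far better than the cross-conjugated acetoxy oxygen could at C3', which makes the acetoxy-bearing carbon the nucleophilic terminus. The cis C2'/C3' relation is the Z geometry carried over by suprafacial addition, which the non-polar solvent, the low temperature and the tight phosphate contact are meant to protect against rotation in a benzylic ion pair, and the absolute sense (2'R,3'R) comes from the 3,3'-aryl pocket of the catalyst because the C4 substituent differentiates the two faces of 16 only weakly. Slow addition of 12 to an excess of 15 keeps 16 dilute so that alkylation of a second ring D at C6' does not compete.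

**Step 12**
Reactants: 17 hexa-O-benzyl 3'-acetate
Product: 18 (2R,3R)-5,7-bis(benzyloxy)-2-[3,4-bis(benzyloxy)phenyl]-8-{(2S,4S)-7-(benzyloxy)-2-[4-(benzyloxy)phenyl]chroman-4-yl}chroman-3-ol
Conditions: K2CO3 (catalytic), MeOH/THF, rt
Reagents that add atoms: none
Why: Base-catalysed transesterification of a secondary acetate, harmless to C2' because no free para-phenol is present to open ring F.

**Step 13**
Reactants: 18 hexa-O-benzyl 3'-ol
Product: 19 (2R,3R)-2-(3,4-dihydroxyphenyl)-8-[(2S,4S)-7-hydroxy-2-(4-hydroxyphenyl)chroman-4-yl]chroman-3,5,7-triol (target)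
Conditions: H2 (1 atm), Pd(OH)2/C, THF/MeOH, rt
Reagents that add atoms: none
Why: Hydrogenolysis of aryl benzyl ethers over Pd(OH)2 on carbon, the usual neutral end-game for flavan oligomers, which leaves the ring C and ring F ethers and all four stereocentres untouched.

**Compound list**

1 | 7-hydroxychromone | O=c1ccoc2cc(O)ccc12 | starting material
2 | 7-(benzyloxy)chromone | O=c1ccoc2cc(OCc3ccccc3)ccc12 | intermediate
3 | 4-(benzyloxy)phenylboronic acid | OB(O)c1ccc(OCc2ccccc2)cc1 | starting material
4 | (2S)-7-(benzyloxy)-2-[4-(benzyloxy)phenyl]chroman-4-one | O=C1C[C@@H](c2ccc(OCc3ccccc3)cc2)Oc2cc(OCc3ccccc3)ccc12 | intermediate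
5 | 3,5-bis(benzyloxy)phenol | Oc1cc(OCc2ccccc2)cc(OCc2ccccc2)c1 | starting material
6 | 1,3-bis(benzyloxy)-5-(methoxymethoxy)benzene | COCOc1cc(OCc2ccccc2)cc(OCc2ccccc2)c1 | intermediate
7 | 2,4-bis(benzyloxy)-6-(methoxymethoxy)phenyllithium (formed in the flask) | [Li]c1c(OCOC)cc(OCc2ccccc2)cc1OCc1ccccc1 | intermediate
8 | (2S,4S)-7-(benzyloxy)-2-[4-(benzyloxy)phenyl]-4-[2,4-bis(benzyloxy)-6-(methoxymethoxy)phenyl]chroman-4-ol | c5ccccc5COc1ccc([C@@H]2C[C@@](O)(c3c(OCOC)cc(OCc5ccccc5)cc3OCc3ccccc3)c3ccc(OCc5ccccc5)cc3O2)cc1 | intermediate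
9 | (2S,4S)-7-(benzyloxy)-2-[4-(benzyloxy)phenyl]-4-[2,4-bis(benzyloxy)-6-(methoxymethoxy)phenyl]chroman, 2,4-cis | c5ccccc5COc1ccc([C@@H]2C[C@H](c3c(OCOC)cc(OCc5ccccc5)cc3OCc3ccccc3)c3ccc(OCc5ccccc5)cc3O2)cc1 | intermediate
10 | 3,5-bis(benzyloxy)-2-{(2S,4S)-7-(benzyloxy)-2-[4-(benzyloxy)phenyl]chroman-4-yl}phenol | c5ccccc5COc1ccc([C@@H]2C[C@H](c3c(O)cc(OCc5ccccc5)cc3OCc3ccccc3)c3ccc(OCc5ccccc5)cc3O2)cc1 | intermediate
11 | 4,6-bis(benzyloxy)-3-{(2S,4S)-7-(benzyloxy)-2-[4-(benzyloxy)phenyl]chroman-4-yl}-2-hydroxybenzaldehyde | c5ccccc5COc1ccc([C@@H]2C[C@H](c3c(OCc5ccccc5)cc(OCc5ccccc5)c(C=O)c3O)c3ccc(OCc5ccccc5)cc3O2)cc1 | intermediate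
12 | 3,5-bis(benzyloxy)-2-{(2S,4S)-7-(benzyloxy)-2-[4-(benzyloxy)phenyl]chroman-4-yl}-6-(hydroxymethyl)phenol | c5ccccc5COc1ccc([C@@H]2C[C@H](c3c(OCc5ccccc5)cc(OCc5ccccc5)c(CO)c3O)c3ccc(OCc5ccccc5)cc3O2)cc1 | intermediate
13 | 3,4-bis(benzyloxy)benzaldehyde | O=Cc1ccc(OCc2ccccc2)c(OCc2ccccc2)c1 | starting material
14 | 1,2-bis(benzyloxy)-4-ethynylbenzene | C#Cc1ccc(OCc2ccccc2)c(OCc2ccccc2)c1 | intermediate
15 | (Z)-2-[3,4-bis(benzyloxy)phenyl]ethenyl acetate | CC(=O)O/C=C\c1ccc(OCc2ccccc2)c(OCc2ccccc2)c1 | intermediate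
16 | 3,5-bis(benzyloxy)-2-{(2S,4S)-7-(benzyloxy)-2-[4-(benzyloxy)phenyl]chroman-4-yl}-6-methylidenecyclohexa-2,4-dien-1-one (formed in the flask) | c5ccccc5COc1ccc([C@@H]2C[C@H](C3=C(OCc5ccccc5)C=C(OCc5ccccc5)C(=C)C3=O)c3ccc(OCc5ccccc5)cc3O2)cc1 | intermediate
17 | (2R,3R)-5,7-bis(benzyloxy)-2-[3,4-bis(benzyloxy)phenyl]-8-{(2S,4S)-7-(benzyloxy)-2-[4-(benzyloxy)phenyl]chroman-4-yl}chroman-3-yl acetate | c5ccccc5COc1ccc([C@@H]2C[C@H](c3c(OCc5ccccc5)cc(OCc5ccccc5)c4c3O[C@H](c3ccc(OCc5ccccc5)c(OCc5ccccc5)c3)[C@H](OC(C)=O)C4)c3ccc(OCc5ccccc5)cc3O2)cc1 | intermediate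
18 | (2R,3R)-5,7-bis(benzyloxy)-2-[3,4-bis(benzyloxy)phenyl]-8-{(2S,4S)-7-(benzyloxy)-2-[4-(benzyloxy)phenyl]chroman-4-yl}chroman-3-ol | c5ccccc5COc1ccc([C@@H]2C[C@H](c3c(OCc5ccccc5)cc(OCc5ccccc5)c4c3O[C@H](c3ccc(OCc5ccccc5)c(OCc5ccccc5)c3)[C@H](O)C4)c3ccc(OCc5ccccc5)cc3O2)cc1 | intermediate
19 | (2R,3R)-2-(3,4-dihydroxyphenyl)-8-[(2S,4S)-7-hydroxy-2-(4-hydroxyphenyl)chroman-4-yl]chroman-3,5,7-triol | Oc1ccc([C@@H]2C[C@H](c3c(O)cc(O)c4c3O[C@H](c3ccc(O)c(O)c3)[C@H](O)C4)c3ccc(O)cc3O2)cc1 | target

**Totals**

Total step count: 13. Longest linear sequence: 10 steps (1, 2, 4, 5, 6, 7, 8, 11, 12, 13).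

**Steps most likely to fail**

**Step 11.**
- The addition may turn stepwise, so that rotation in a long-lived, strongly stabilised benzylic ion pair erases the cis relation.
- The phosphate may discriminate poorly between the faces, because the enol ester offers it no hydrogen-bond donor.
- The sluggish dienophile may lose out to self-alkylation of ring D at C6'.

The fallback uses known chemistry only. It sets out from flavanone 4 and comes back at target 19. Commercial (−)-epicatechin is perbenzylated (BnBr, NaH, DMF, 0 °C) to penta-O-benzyl-(−)-epicatechin F1. NBS in CH2Cl2 at −78 °C brominates the most nucleophilic position to give the 8-bromide F2, and n-BuLi exchange at −78 °C gives the 8-lithio compound F3. This is added to 4 as in step 4 to give the tertiary alcohol F4. Et3SiH with CF3CO2H as in step 5 gives the 2,4-cis hepta-O-benzyl ether F5, and hydrogenolysis as in step 13 gives 19. Ring F and its two stereocentres are then bought, not made.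

**Step 4.** The hindered aryl anion may take a proton from C3 of the flavanone in place of adding to the carbonyl. β-Elimination of the ring A phenoxide would follow, which opens ring C and erases C2.

The fallback turns the enolisation to use. It sets out from 4 and from aryllithium 7 and comes back at 9. KN(SiMe3)2 is added at −78 °C to 4 and N-(5-chloro-2-pyridyl)bis(trifluoromethanesulfonimide) in THF, so that the enolate is trapped at once as the flav-3-en-4-yl triflate F6. Aryllithium 7 is transmetalated with ZnCl2 to the arylzinc chloride F7. Negishi coupling (Pd(OAc)2, SPhos, THF, 50 °C) gives the 4-arylflav-3-ene F8. Under the conditions of step 5, protonation at C3 produces the same C4 cation and hence 9.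

**Step 7.** Formylation may be slow at the crowded magnesium phenoxide. The hydroxymethyl phenoxide intermediate may also lose hydroxide and alkylate a second ring D.

The fallback sets out from 10 and comes back at 12, bypassing 11 and step 8. Boronate-templated ortho-hydroxymethylation (PhB(OH)2, paraformaldehyde, catalytic propionic acid, toluene, reflux with a water separator) gives the 2-phenyl-4H-1,3,2-benzodioxaborin F9. Exchange with propane-1,3-diol in THF at rt then releases 12.

**Further compounds**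

F1 | step 11 | (2R,3R)-3,5,7-tris(benzyloxy)-2-[3,4-bis(benzyloxy)phenyl]chroman (penta-O-benzyl-(−)-epicatechin) | c1ccccc1COc1cc(OCc2ccccc2)c2c(c1)O[C@H](c1ccc(OCc3ccccc3)c(OCc3ccccc3)c1)[C@H](OCc1ccccc1)C2
F2 | step 11 | (2R,3R)-8-bromo-3,5,7-tris(benzyloxy)-2-[3,4-bis(benzyloxy)phenyl]chroman | c1ccccc1COc1cc(OCc2ccccc2)c2c(c1Br)O[C@H](c1ccc(OCc3ccccc3)c(OCc3ccccc3)c1)[C@H](OCc1ccccc1)C2
F3 | step 11 | (2R,3R)-8-lithio-3,5,7-tris(benzyloxy)-2-[3,4-bis(benzyloxy)phenyl]chroman | c1ccccc1COc1cc(OCc2ccccc2)c2c(c1[Li])O[C@H](c1ccc(OCc3ccccc3)c(OCc3ccccc3)c1)[C@H](OCc1ccccc1)C2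
F4 | step 11 | (2S,4S)-7-(benzyloxy)-2-[4-(benzyloxy)phenyl]-4-{(2R,3R)-3,5,7-tris(benzyloxy)-2-[3,4-bis(benzyloxy)phenyl]chroman-8-yl}chroman-4-ol | c5ccccc5COc1ccc([C@@H]2C[C@@](O)(c3c(OCc5ccccc5)cc(OCc5ccccc5)c4c3O[C@H](c3ccc(OCc5ccccc5)c(OCc5ccccc5)c3)[C@H](OCc3ccccc3)C4)c3ccc(OCc5ccccc5)cc3O2)cc1
F5 | step 11 | hepta-O-benzyl ether of 19 (2S,4S,2'R,3'R) | c5ccccc5COc1ccc([C@@H]2C[C@H](c3c(OCc5ccccc5)cc(OCc5ccccc5)c4c3O[C@H](c3ccc(OCc5ccccc5)c(OCc5ccccc5)c3)[C@H](OCc3ccccc3)C4)c3ccc(OCc5ccccc5)cc3O2)cc1
F6 | step 4 | (2S)-7-(benzyloxy)-2-[4-(benzyloxy)phenyl]-2H-chromen-4-yl trifluoromethanesulfonate | c5ccccc5COc1ccc([C@@H]2C=C(OS(=O)(=O)C(F)(F)F)c3ccc(OCc5ccccc5)cc3O2)cc1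
F7 | step 4 | [2,4-bis(benzyloxy)-6-(methoxymethoxy)phenyl]zinc chloride | Cl[Zn]c1c(OCOC)cc(OCc2ccccc2)cc1OCc1ccccc1
F8 | step 4 | (2S)-7-(benzyloxy)-2-[4-(benzyloxy)phenyl]-4-[2,4-bis(benzyloxy)-6-(methoxymethoxy)phenyl]-2H-chromene | c5ccccc5COc1ccc([C@@H]2C=C(c3c(OCOC)cc(OCc5ccccc5)cc3OCc3ccccc3)c3ccc(OCc5ccccc5)cc3O2)cc1
F9 | step 7 | 5,7-bis(benzyloxy)-8-{(2S,4S)-7-(benzyloxy)-2-[4-(benzyloxy)phenyl]chroman-4-yl}-2-phenyl-4H-1,3,2-benzodioxaborin | c5ccccc5COc1ccc([C@@H]2C[C@H](c3c(OCc5ccccc5)cc(OCc5ccccc5)c4c3OB(c3ccccc3)OC4)c3ccc(OCc5ccccc5)cc3O2)cc1
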